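**Retrosynthetic overview**
1. Side chain: the (E)-C13=C14 alkene comes from zirconium-catalysed methylalumination of a C13≡C14 alkyne, itself made from a C12 iodide; the C8 oxygen is silylated first so that it cannot close a C8–O–C12 tetrahydrofuran.
2. Ring B (formed second): the strategy rests on the tertiary carbinol C8 (OH, C17) of ring B being bonded to C9, which carries C11–C12(=O), a γ-hydroxy ester. Cutting C8–C9 gives a C8 methyl ketone on the C5 arm (C6–C7) and an (E)-enoate C9=C11–C12 on C10, trans on ring A; SmI2 closes it.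
3. C3 bromide: set equatorial on ring A before ring B exists, by hydrogenation of the C2=C3 bromoalkene made from the C3 ketone.
4. Ring A (formed first): the C5 arm by conjugate addition to the C3 enone anti to the C10 acetal, C4 gem-dimethyl by enolate methylation, and the enone from an asymmetric Diels–Alder reaction of a 2-siloxydiene with methacrolein, which sets C10.

Key step: step 12

**Remarks and assumptions**
- Locants C1–C20 are the labdane locants of the target and are used for all intermediates.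
- Assumption: the (R)-oxazaborolidinium catalyst is taken to give the (1R)-aldehyde in step 2; if the first correlation shows the opposite sense, the (S)-catalyst is used and nothing else changes.
- The C3 bromide is a spectator in the ring closure. It is installed early because the bromoalkene hydrogenation must come before any other C=C bond, and because acid unmasking of C3 after ring closure would lactonise the γ-hydroxy ester. The ester is tert-butyl for the same reason.

**Route**

Step 1
Reactants: 1 3-methylbut-3-en-2-one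
Product: 2 2-methyl-3-(triisopropylsilyloxy)buta-1,3-diene
Conditions: i-Pr3SiOTf, Et3N, CH2Cl2, 0 °C → rt
Reagents that add atoms: triisopropylsilyl trifluoromethanesulfonate, CC(C)[Si](OS(=O)(=O)C(F)(F)F)(C(C)C)C(C)C
Why: Soft enolisation (silyl triflate and amine) removes a proton of the acetyl methyl group and should give the cross-conjugated 2-siloxydiene, as in standard silyl enol ether formation from enones; no stereocentre is formed.

Step 2
Reactants: 2 2-methyl-3-(triisopropylsilyloxy)buta-1,3-diene; 3 methacrolein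
Product: 4 (1R)-1,3-dimethyl-4-(triisopropylsilyloxy)cyclohex-3-ene-1-carbaldehyde
Conditions: (R)-3,3-diphenyl-1-(2-methylphenyl)tetrahydro-1H,3H-pyrrolo[1,2-c][1,3,2]oxazaborole (20 mol%), Tf2NH (20 mol%), CH2Cl2, −78 °C
Reagents that add atoms: none
Why: Lewis-acid-catalysed asymmetric Diels–Alder reaction, in which the diene terminus next to the siloxy carbon bonds to the β-carbon of the coordinated enal so that C3–O lies 1,4 to the new quaternary C10, and the chiral oxazaborolidinium blocks one face of the s-trans enal, which should set C10 as (R).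

Step 3
Reactants: 4 (1R)-1,3-dimethyl-4-(triisopropylsilyloxy)cyclohex-3-ene-1-carbaldehyde
Product: 5 (1R)-1,3-dimethyl-4-oxocyclohex-2-ene-1-carbaldehyde
Conditions: Pd(OAc)2 (1.05 equiv), MeCN, 40 °C
Reagents that add atoms: none
Why: Saegusa–Ito oxidation, in which the silyl enol ether gives a palladium enolate at C4 and β-hydride elimination toward the ring hydrogen at C5 should give the conjugated C4=C5 enone without touching the quaternary C10.

Step 4
Reactants: 5 (1R)-1,3-dimethyl-4-oxocyclohex-2-ene-1-carbaldehyde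
Product: 6 (4R)-4-(1,3-dioxolan-2-yl)-2,4-dimethylcyclohex-2-en-1-one
Conditions: Me3SiOCH2CH2OSiMe3, Me3SiOTf (5 mol%), CH2Cl2, −78 → −20 °C
Reagents that add atoms: 1,2-bis(trimethylsilyloxy)ethane, C[Si](C)(C)OCCO[Si](C)(C)C
Why: Silyl-triflate-catalysed acetalisation with the bis-silyl ether of ethylene glycol is selective for an aldehyde over a conjugated ketone and turns C9 into a branched group clearly larger than the C10 methyl; no stereocentre changes.

Step 5
Reactants: 6 (4R)-4-(1,3-dioxolan-2-yl)-2,4-dimethylcyclohex-2-en-1-one; 7 2-(2-bromoethyl)-2-methyl-1,3-dioxolane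
Product: 9 (3R,4R)-4-(1,3-dioxolan-2-yl)-2,4-dimethyl-3-[2-(2-methyl-1,3-dioxolan-2-yl)ethyl]-1-(trimethylsilyloxy)cyclohex-1-ene, via Grignard reagent 8 (not isolated)
Conditions: 7, Mg, THF, 25 °C; then CuBr·SMe2 (10 mol%), Me3SiCl (2 equiv), 6, THF, −78 → −40 °C; Et3N quench
Reagents that add atoms: chlorotrimethylsilane, C[Si](C)(C)Cl
Why: Copper-catalysed, chlorosilane-accelerated conjugate addition of a Grignard reagent, in which the nucleophile should enter C5 axially and anti to the larger dioxolanyl group on C10 (syn to the methyl), setting C5 with the chain trans to C9, while Me3SiCl traps the C3=C4 enolate regiospecifically.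

Step 6
Reactants: 9 (3R,4R)-4-(1,3-dioxolan-2-yl)-2,4-dimethyl-3-[2-(2-methyl-1,3-dioxolan-2-yl)ethyl]-1-(trimethylsilyloxy)cyclohex-1-ene
Product: 11 (3S,4R)-4-(1,3-dioxolan-2-yl)-2,2,4-trimethyl-3-[2-(2-methyl-1,3-dioxolan-2-yl)ethyl]cyclohexan-1-one, via lithium enolate 10 (not isolated)
Conditions: MeLi (1.1 equiv), THF, 0 °C; then MeI (5 equiv), DMPU, −78 °C → rt
Reagents that add atoms: iodomethane, CI
Why: Cleavage of the silyl enol ether by MeLi gives the regiodefined C3–C4 lithium enolate, and its C-methylation at C4 (enolate alkylation) installs the gem-dimethyl group without touching C5 or C10.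

Step 7
Reactants: 11 (3S,4R)-4-(1,3-dioxolan-2-yl)-2,2,4-trimethyl-3-[2-(2-methyl-1,3-dioxolan-2-yl)ethyl]cyclohexan-1-one
Product: 13 (4R,5R)-4-(1,3-dioxolan-2-yl)-4,6,6-trimethyl-5-[2-(2-methyl-1,3-dioxolan-2-yl)ethyl]cyclohex-1-en-1-yl trifluoromethanesulfonate, via potassium enolate 12 (not isolated)
Conditions: KN(SiMe3)2, THF, −78 °C; then PhNTf2, −78 °C → rt
Reagents that add atoms: N-phenylbis(trifluoromethanesulfonimide), O=S(=O)(N(c1ccccc1)S(=O)(=O)C(F)(F)F)C(F)(F)F
Why: Only C2 carries α-hydrogens, so deprotonation and O-sulfonylation (enol triflate formation) can give only the C2=C3 enol triflate.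

Step 8
Reactants: 13 (4R,5R)-4-(1,3-dioxolan-2-yl)-4,6,6-trimethyl-5-[2-(2-methyl-1,3-dioxolan-2-yl)ethyl]cyclohex-1-en-1-yl trifluoromethanesulfonate
Product: 14 2-[(1R,6S)-4-bromo-1,5,5-trimethyl-6-[2-(2-methyl-1,3-dioxolan-2-yl)ethyl]cyclohex-3-en-1-yl]-1,3-dioxolane
Conditions: Ni(OAc)2·4H2O (10 mol%), 1,5-cyclooctadiene (20 mol%), Zn (20 mol%), LiBr (3 equiv), DMA/THF, rt
Reagents that add atoms: lithium bromide, [Li+].[Br-]
Why: Nickel-catalysed halogen exchange of an enol triflate (oxidative addition to zerovalent nickel, triflate-for-bromide exchange, reductive elimination) is a known route to alkenyl bromides and leaves acetals untouched.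

Step 9
Reactants: 14 2-[(1R,6S)-4-bromo-1,5,5-trimethyl-6-[2-(2-methyl-1,3-dioxolan-2-yl)ethyl]cyclohex-3-en-1-yl]-1,3-dioxolane
Product: 15 2-[(1R,2S,4R)-4-bromo-1,3,3-trimethyl-2-[2-(2-methyl-1,3-dioxolan-2-yl)ethyl]cyclohexyl]-1,3-dioxolane
Conditions: Mn(dpm)3 (10 mol%; dpm = dipivaloylmethanate), PhSiH3, t-BuOOH, i-PrOH, rt
Reagents that add atoms: none
Why: Metal-hydride hydrogen-atom-transfer hydrogenation of an alkenyl halide, in which H adds to C2 to give the bromine-stabilised C3 radical and the second hydrogen should arrive on the axial face away from the axial C4 methyl, so that bromine ends equatorial (3R), the thermodynamically preferred epimer.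

Step 10
Reactants: 15 2-[(1R,2S,4R)-4-bromo-1,3,3-trimethyl-2-[2-(2-methyl-1,3-dioxolan-2-yl)ethyl]cyclohexyl]-1,3-dioxolane
Product: 16 (1R,2S,4R)-4-bromo-1,3,3-trimethyl-2-(3-oxobutyl)cyclohexane-1-carbaldehyde
Conditions: aq. HCl (2 M), THF, rt
Reagents that add atoms: water, O
Why: Acid hydrolysis of both dioxolanes (acetal cleavage) frees the C9 aldehyde and the C8 methyl ketone; the aldehyde has no α-hydrogen and the equatorial neopentyl bromide is inert to aqueous acid, so no stereocentre is at risk.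

Step 11
Reactants: 16 (1R,2S,4R)-4-bromo-1,3,3-trimethyl-2-(3-oxobutyl)cyclohexane-1-carbaldehyde; 17 tert-butyl diethylphosphonoacetate
Product: 18 tert-butyl (2E)-3-[(1S,2S,4R)-4-bromo-1,3,3-trimethyl-2-(3-oxobutyl)cyclohexyl]prop-2-enoate
Conditions: LiCl, DBU, MeCN, rt
Reagents that add atoms: none
Why: Horner–Wadsworth–Emmons olefination under LiCl/amine conditions should react with the aldehyde and not with the methyl ketone, and gives the (E)-enoate by the usual selectivity of stabilised phosphonate anions.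

Step 12
Reactants: 18 tert-butyl (2E)-3-[(1S,2S,4R)-4-bromo-1,3,3-trimethyl-2-(3-oxobutyl)cyclohexyl]prop-2-enoate
Product: 19 tert-butyl 2-[(1S,2S,4aS,6R,8aR)-6-bromo-2-hydroxy-2,5,5,8a-tetramethyldecahydronaphthalen-1-yl]acetate
Conditions: SmI2 (2.5 equiv, 0.1 M in THF), MeOH (10 equiv), THF, −78 → 0 °C, no HMPA
Reagents that add atoms: none
Why: SmI2 transfers one electron to the C8 methyl ketone to give a samarium ketyl whose carbon adds to the enoate β-carbon C9, and a second electron turns the C11 radical into a samarium enolate that methanol protonates. This is the known SmI2 ketyl–olefin reductive cyclisation of a ketone onto an α,β-unsaturated ester. Ring B closes 6-exo-trig through a chair fused to the ring A chair, in which the C5 and C10 arms are trans and both equatorial. At C8 the bulky samarium-bound oxygen should take the equatorial site, away from the axial C10 methyl, so that C17 is axial and the hydroxyl equatorial; at C9 the enoate arm stays equatorial (H9 axial, anti to C20), which gives the trans hydroxyl/C11 relation of the target. The step needs ketyl formation to win over C–Br reduction and over lactonisation: a secondary bromide is not reduced at a useful rate by SmI2 in THF/MeOH without HMPA, and the tert-butyl ester resists attack by the samarium alkoxide.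

Step 13
Reactants: 19 tert-butyl 2-[(1S,2S,4aS,6R,8aR)-6-bromo-2-hydroxy-2,5,5,8a-tetramethyldecahydronaphthalen-1-yl]acetate
Product: 20 tert-butyl 2-[(1S,2S,4aS,6R,8aR)-6-bromo-2,5,5,8a-tetramethyl-2-(triethylsilyloxy)decahydronaphthalen-1-yl]acetate
Conditions: Et3SiOTf (1.2 equiv), 2,6-lutidine, CH2Cl2, −78 → −40 °C
Reagents that add atoms: triethylsilyl trifluoromethanesulfonate, CC[Si](CC)(CC)OS(=O)(=O)C(F)(F)F
Why: Silylation of the tertiary C8 alcohol with a silyl triflate and a hindered base at low temperature is standard and faster than attack on the tert-butyl ester, and the ether keeps the C8 oxygen from closing a tetrahydrofuran onto C12 in the following steps.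

Step 14
Reactants: 20 tert-butyl 2-[(1S,2S,4aS,6R,8aR)-6-bromo-2,5,5,8a-tetramethyl-2-(triethylsilyloxy)decahydronaphthalen-1-yl]acetate
Product: 21 2-[(1S,2S,4aS,6R,8aR)-6-bromo-2,5,5,8a-tetramethyl-2-(triethylsilyloxy)decahydronaphthalen-1-yl]ethan-1-ol
Conditions: i-Bu2AlH (3.5 equiv), CH2Cl2, −78 → 0 °C; Rochelle salt work-up
Reagents that add atoms: none
Why: Hydride reduction of the ester by i-Bu2AlH gives the C12 primary alcohol, and alkyl bromides and silyl ethers are inert to this reagent at low temperature.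

Step 15
Reactants: 21 2-[(1S,2S,4aS,6R,8aR)-6-bromo-2,5,5,8a-tetramethyl-2-(triethylsilyloxy)decahydronaphthalen-1-yl]ethan-1-ol
Product: 22 {[(1S,2S,4aS,6R,8aR)-6-bromo-1-(2-iodoethyl)-2,5,5,8a-tetramethyldecahydronaphthalen-2-yl]oxy}triethylsilane
Conditions: I2, PPh3, imidazole, CH2Cl2, 0 °C → rt
Reagents that add atoms: iodine, II
Why: Appel-type iodination (alkoxyphosphonium formation and displacement by iodide at the unhindered primary C12) runs under buffered conditions that leave the silyl ether and the secondary bromide alone.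

Step 16
Reactants: 22 {[(1S,2S,4aS,6R,8aR)-6-bromo-1-(2-iodoethyl)-2,5,5,8a-tetramethyldecahydronaphthalen-2-yl]oxy}triethylsilane; 23 lithium acetylide–ethylenediamine complex
Product: 24 {[(1S,2S,4aS,6R,8aR)-6-bromo-1-(but-3-yn-1-yl)-2,5,5,8a-tetramethyldecahydronaphthalen-2-yl]oxy}triethylsilane
Conditions: LiC≡CH·H2NCH2CH2NH2 (3 equiv), DMSO, rt
Reagents that add atoms: none
Why: Displacement of the primary iodide by acetylide in a dipolar aprotic solvent (alkyne alkylation) adds C13 and C14, while the equatorial neopentyl C3 bromide allows neither backside attack nor anti elimination.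

Step 17
Reactants: 24 {[(1S,2S,4aS,6R,8aR)-6-bromo-1-(but-3-yn-1-yl)-2,5,5,8a-tetramethyldecahydronaphthalen-2-yl]oxy}triethylsilane
Product: 26 methyl (2E)-5-[(1S,2S,4aS,6R,8aR)-6-bromo-2,5,5,8a-tetramethyl-2-(triethylsilyloxy)decahydronaphthalen-1-yl]-3-methylpent-2-enoate, via alkenylalane 25 (not isolated)
Conditions: Me3Al (3 equiv), Cp2ZrCl2 (0.5 equiv), CH2Cl2, 0 °C → rt; then ClCO2Me, rt
Reagents that add atoms: trimethylaluminium, C[Al](C)C; methyl chloroformate, COC(=O)Cl
Why: Zirconium-catalysed methylalumination (Negishi carboalumination) adds CH3 and Al syn across the terminal alkyne with methyl on the internal carbon C13, and acylation of the alkenylalane by the chloroformate with retention fixes the (E)-C13=C14 geometry.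

Step 18
Reactants: 26 methyl (2E)-5-[(1S,2S,4aS,6R,8aR)-6-bromo-2,5,5,8a-tetramethyl-2-(triethylsilyloxy)decahydronaphthalen-1-yl]-3-methylpent-2-enoate
Product: 27 (2E)-5-[(1S,2S,4aS,6R,8aR)-6-bromo-2,5,5,8a-tetramethyl-2-(triethylsilyloxy)decahydronaphthalen-1-yl]-3-methylpent-2-en-1-ol
Conditions: i-Bu2AlH (2.5 equiv), CH2Cl2, −78 °C
Reagents that add atoms: none
Why: 1,2-Reduction of the α,β-unsaturated ester by i-Bu2AlH at low temperature gives the C15 allylic alcohol without changing the alkene geometry, the bromide or the silyl ether.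

Step 19
Reactants: 27 (2E)-5-[(1S,2S,4aS,6R,8aR)-6-bromo-2,5,5,8a-tetramethyl-2-(triethylsilyloxy)decahydronaphthalen-1-yl]-3-methylpent-2-en-1-ol
Product: 28 (2E)-5-[(1S,2S,4aS,6R,8aR)-6-bromo-2-hydroxy-2,5,5,8a-tetramethyldecahydronaphthalen-1-yl]-3-methylpent-2-en-1-ol
Conditions: Bu4NF, THF, rt → 40 °C
Reagents that add atoms: none
Why: Fluoride cleavage of the triethylsilyl ether (desilylation) frees the tertiary C8 alcohol under conditions that do not ionise it and leave the allylic alcohol and the bromide untouched.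

**Compound list**
1 | 3-methylbut-3-en-2-one | CC(=O)C(C)=C | starting material
2 | 2-methyl-3-(triisopropylsilyloxy)buta-1,3-diene | C=C(C)C(=C)O[Si](C(C)C)(C(C)C)C(C)C | intermediate
3 | methacrolein | CC(=C)C=O | starting material
4 | (1R)-1,3-dimethyl-4-(triisopropylsilyloxy)cyclohex-3-ene-1-carbaldehyde | O=C[C@]1(C)CCC(O[Si](C(C)C)(C(C)C)C(C)C)=C(C)C1 | intermediate
5 | (1R)-1,3-dimethyl-4-oxocyclohex-2-ene-1-carbaldehyde | O=C[C@]1(C)CCC(=O)C(C)=C1 | intermediate
6 | (4R)-4-(1,3-dioxolan-2-yl)-2,4-dimethylcyclohex-2-en-1-one | O1CCOC1[C@]2(C)CCC(=O)C(C)=C2 | intermediate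
7 | 2-(2-bromoethyl)-2-methyl-1,3-dioxolane | CC1(CCBr)OCCO1 | starting material
8 | [2-(2-methyl-1,3-dioxolan-2-yl)ethyl]magnesium bromide | CC1(CC[Mg]Br)OCCO1 | intermediate (not isolated)
9 | (3R,4R)-4-(1,3-dioxolan-2-yl)-2,4-dimethyl-3-[2-(2-methyl-1,3-dioxolan-2-yl)ethyl]-1-(trimethylsilyloxy)cyclohex-1-ene (C5 chain trans to the C10 acetal) | O1CCOC1[C@]2(C)CCC(O[Si](C)(C)C)=C(C)[C@H]2CCC3(C)OCCO3 | intermediate
10 | lithium C3–C4 enolate corresponding to 9 | O1CCOC1[C@]2(C)CCC(O[Li])=C(C)[C@H]2CCC3(C)OCCO3 | intermediate (not isolated)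
11 | (3S,4R)-4-(1,3-dioxolan-2-yl)-2,2,4-trimethyl-3-[2-(2-methyl-1,3-dioxolan-2-yl)ethyl]cyclohexan-1-one | O1CCOC1[C@]2(C)CCC(=O)C(C)(C)[C@H]2CCC3(C)OCCO3 | intermediate
12 | potassium C2=C3 enolate of 11 | O1CCOC1[C@]2(C)CC=C(O[K])C(C)(C)[C@H]2CCC3(C)OCCO3 | intermediate (not isolated)
13 | (4R,5R)-4-(1,3-dioxolan-2-yl)-4,6,6-trimethyl-5-[2-(2-methyl-1,3-dioxolan-2-yl)ethyl]cyclohex-1-en-1-yl trifluoromethanesulfonate | O1CCOC1[C@]2(C)CC=C(OS(=O)(=O)C(F)(F)F)C(C)(C)[C@H]2CCC3(C)OCCO3 | intermediate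
14 | 2-[(1R,6S)-4-bromo-1,5,5-trimethyl-6-[2-(2-methyl-1,3-dioxolan-2-yl)ethyl]cyclohex-3-en-1-yl]-1,3-dioxolane | O1CCOC1[C@]2(C)CC=C(Br)C(C)(C)[C@H]2CCC3(C)OCCO3 | intermediate
15 | 2-[(1R,2S,4R)-4-bromo-1,3,3-trimethyl-2-[2-(2-methyl-1,3-dioxolan-2-yl)ethyl]cyclohexyl]-1,3-dioxolane (Br equatorial) | O1CCOC1[C@]2(C)CC[C@@H](Br)C(C)(C)[C@H]2CCC3(C)OCCO3 | intermediate
16 | (1R,2S,4R)-4-bromo-1,3,3-trimethyl-2-(3-oxobutyl)cyclohexane-1-carbaldehyde | O=C[C@]1(C)CC[C@@H](Br)C(C)(C)[C@H]1CCC(C)=O | intermediate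
17 | tert-butyl diethylphosphonoacetate | CCOP(=O)(CC(=O)OC(C)(C)C)OCC | starting material
18 | tert-butyl (2E)-3-[(1S,2S,4R)-4-bromo-1,3,3-trimethyl-2-(3-oxobutyl)cyclohexyl]prop-2-enoate | CC(C)(C)OC(=O)/C=C/[C@]1(C)CC[C@@H](Br)C(C)(C)[C@H]1CCC(C)=O | intermediate
19 | tert-butyl 2-[(1S,2S,4aS,6R,8aR)-6-bromo-2-hydroxy-2,5,5,8a-tetramethyldecahydronaphthalen-1-yl]acetate | CC(C)(C)OC(=O)C[C@H]1[C@]2(C)CC[C@@H](Br)C(C)(C)[C@H]2CC[C@]1(C)O | intermediate
20 | tert-butyl 2-[(1S,2S,4aS,6R,8aR)-6-bromo-2,5,5,8a-tetramethyl-2-(triethylsilyloxy)decahydronaphthalen-1-yl]acetate | CC(C)(C)OC(=O)C[C@H]1[C@]2(C)CC[C@@H](Br)C(C)(C)[C@H]2CC[C@]1(C)O[Si](CC)(CC)CC | intermediate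
21 | 2-[(1S,2S,4aS,6R,8aR)-6-bromo-2,5,5,8a-tetramethyl-2-(triethylsilyloxy)decahydronaphthalen-1-yl]ethan-1-ol | OCC[C@H]1[C@]2(C)CC[C@@H](Br)C(C)(C)[C@H]2CC[C@]1(C)O[Si](CC)(CC)CC | intermediate
22 | {[(1S,2S,4aS,6R,8aR)-6-bromo-1-(2-iodoethyl)-2,5,5,8a-tetramethyldecahydronaphthalen-2-yl]oxy}triethylsilane | ICC[C@H]1[C@]2(C)CC[C@@H](Br)C(C)(C)[C@H]2CC[C@]1(C)O[Si](CC)(CC)CC | intermediate
23 | lithium acetylide–ethylenediamine complex | [Li]C#C.NCCN | starting material
24 | {[(1S,2S,4aS,6R,8aR)-6-bromo-1-(but-3-yn-1-yl)-2,5,5,8a-tetramethyldecahydronaphthalen-2-yl]oxy}triethylsilane | C#CCC[C@H]1[C@]2(C)CC[C@@H](Br)C(C)(C)[C@H]2CC[C@]1(C)O[Si](CC)(CC)CC | intermediate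
25 | (E)-alkenyldimethylalane from methylalumination of 24 (Al on C14, cis to the new C13 methyl) | C/C(=C\[Al](C)C)CC[C@H]1[C@]2(C)CC[C@@H](Br)C(C)(C)[C@H]2CC[C@]1(C)O[Si](CC)(CC)CC | intermediate (not isolated)
26 | methyl (2E)-5-[(1S,2S,4aS,6R,8aR)-6-bromo-2,5,5,8a-tetramethyl-2-(triethylsilyloxy)decahydronaphthalen-1-yl]-3-methylpent-2-enoate | C/C(=C\C(=O)OC)CC[C@H]1[C@]2(C)CC[C@@H](Br)C(C)(C)[C@H]2CC[C@]1(C)O[Si](CC)(CC)CC | intermediate
27 | (2E)-5-[(1S,2S,4aS,6R,8aR)-6-bromo-2,5,5,8a-tetramethyl-2-(triethylsilyloxy)decahydronaphthalen-1-yl]-3-methylpent-2-en-1-ol | C/C(=C\CO)CC[C@H]1[C@]2(C)CC[C@@H](Br)C(C)(C)[C@H]2CC[C@]1(C)O[Si](CC)(CC)CC | intermediate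
28 | (2E)-5-[(1S,2S,4aS,6R,8aR)-6-bromo-2-hydroxy-2,5,5,8a-tetramethyldecahydronaphthalen-1-yl]-3-methylpent-2-en-1-ol (CNP0176777.2) | C/C(=C\CO)CC[C@H]1[C@]2(C)CC[C@@H](Br)C(C)(C)[C@H]2CC[C@]1(C)O | target

**Step count**
Total step count: 19. Longest linear sequence: 19 steps (compound 1 to compound 28).

**Three steps most likely to fail**

Step 12 (ring B closure). The ketyl may be reduced on to the secondary alcohol, or the enoate reduced, without ring closure. Facial selectivity at C8 may be eroded by the 1,3-relation of C17 to the C10 methyl. If stronger reducing conditions are needed, the C3 bromine may be lost. Fallback, from 16 back to 21, closes the same bond by a polar two-electron path. Aldehyde-selective Wittig olefination of 16 with Ph3P=CHCH2SiMe3 at −78 °C should give the allylsilane ketone F1. TiCl4-promoted intramolecular Hosomi–Sakurai addition of its γ-carbon C9 to the C8 ketone (CH2Cl2, −78 °C) should give the 9-vinyl carbinol F2. Et3SiOTf and 2,6-lutidine give the triethylsilyl ether F3. Hydroboration of the C11=C12 vinyl group with 9-BBN and oxidation with NaBO3 then gives the C12 alcohol 21.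

Step 5 (C5 stereocentre). Facial discrimination between the C10 methyl and the C10 dioxolanyl group may be poor, giving C5 epimers, and 1,2-addition may compete at the hindered β-carbon. Fallback, from 9 (as the epimer mixture) back to 11, sets C5 by protonation instead of C–C bond formation. Saegusa–Ito oxidation of 9 with Pd(OAc)2 erases C5 and should give the tetrasubstituted enone F4. Stork reductive methylation (Li, NH3/THF, one equivalent of t-BuOH, then MeI) protonates the β-carbon C5 axially in the chair with the larger C10 acetal equatorial, and the resulting C3–C4 enolate is methylated at C4 to give 11.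

Step 9 (bromoalkene hydrogenation). Hydrogen-atom transfer to C3 instead of C2 would eject bromine and lead to the debrominated ring, and hydrogen delivery to the C3 radical may not be face-selective. Fallback, from 11 back to 15, makes the C–Br bond by substitution with inversion. Reduction of 11 with KBH(s-Bu)3 from the equatorial side should give the axial C3 alcohol F5. Tf2O and pyridine give the triflate F6. Displacement with Bu4NBr in toluene with inversion gives the equatorial bromide 15, bypassing 12 to 14.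

**Further compounds**
F1 | step 12 | (1S,2S,4R)-4-bromo-1,3,3-trimethyl-2-(3-oxobutyl)-1-[3-(trimethylsilyl)prop-1-en-1-yl]cyclohexane | C[Si](C)(C)CC=C[C@]1(C)CC[C@@H](Br)C(C)(C)[C@H]1CCC(C)=O
F2 | step 12 | (1S,2S,4aS,6R,8aR)-6-bromo-1-ethenyl-2,5,5,8a-tetramethyldecahydronaphthalen-2-ol | C=C[C@H]1[C@]2(C)CC[C@@H](Br)C(C)(C)[C@H]2CC[C@]1(C)O
F3 | step 12 | {[(1S,2S,4aS,6R,8aR)-6-bromo-1-ethenyl-2,5,5,8a-tetramethyldecahydronaphthalen-2-yl]oxy}triethylsilane | C=C[C@H]1[C@]2(C)CC[C@@H](Br)C(C)(C)[C@H]2CC[C@]1(C)O[Si](CC)(CC)CC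
F4 | step 5 | (4R)-4-(1,3-dioxolan-2-yl)-2,4-dimethyl-3-[2-(2-methyl-1,3-dioxolan-2-yl)ethyl]cyclohex-2-en-1-one | O1CCOC1[C@]2(C)CCC(=O)C(C)=C2CCC3(C)OCCO3
F5 | step 9 | (1S,3R,4R)-4-(1,3-dioxolan-2-yl)-2,2,4-trimethyl-3-[2-(2-methyl-1,3-dioxolan-2-yl)ethyl]cyclohexan-1-ol (axial OH) | O1CCOC1[C@]2(C)CC[C@H](O)C(C)(C)[C@H]2CCC3(C)OCCO3
F6 | step 9 | trifluoromethanesulfonate of F5 | O1CCOC1[C@]2(C)CC[C@H](OS(=O)(=O)C(F)(F)F)C(C)(C)[C@H]2CCC3(C)OCCO3
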